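The route rests on cutting the furan at its C3–C4 bond (furan numbering), the bond between the ring carbon that carries the C15 chain and the adjacent ring CH, the one place where the heteroaromatic ring conceals an alkene. Ring-closing metathesis of a 1,1-disubstituted alkene onto the vinyl group of a mixed acrolein acetal, followed in the same flask by acid-promoted loss of methanol, closes and aromatises the ring in one operation, so the fragile furan never meets an oxidant, a strong base or a strong acid. The precursor is the complete, unprotected (4S,5R,8S) lactone diol whose chain ends in CH2=C(R)–CH2–O–CH(OMe)–CH=CH2.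

Key step: step 13

Remarks on the chemistry
- Atom labels C1–C15 follow the chain from the lactone carbonyl. (S)-(+)-Linalool of high enantiomeric purity is assumed to be purchasable. The acetal carbon in 18, 19 and 20 is an inconsequential mixture of epimers.
- The C4 and C5 oxygens lie anti across the former E-alkene, so epoxidation followed by invertive lactonisation is used; a syn-dihydroxylation would give the C4 epimer.
- Two temporary silyl ethers are added to the plan. The C8 hydroxyl is masked while the C4–C5 epoxide exists, because a free tertiary alcohol in that position closes onto the epoxide to give a tetrahydrofuran. The C5 hydroxyl is masked while the mixed acetal is made, because acid-catalysed acetal exchange would not single out the primary allylic alcohol.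

Step 1
Reactants: 1 2-methylprop-2-en-1-ol; 2 1-bromobut-2-yne
Product: 4 2-methylidenehept-5-yn-1-ol, via O,C-dilithiated 2-methylprop-2-en-1-ol 3 (not isolated)
Conditions: n-BuLi (2.2 equiv), TMEDA, Et2O, 0 °C to rt; then 2, THF, −78 °C to rt; H2O
Reagents that add atoms: none
Why: Double deprotonation gives the O,C-dilithiated methallyl species, whose allylic carbanion (far more nucleophilic than the alkoxide) displaces the primary propargylic bromide by SN2 (dianion alkylation of methallyl alcohol), turning the methyl carbon into C15 and attaching C14.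

Step 2
Reactants: 4 2-methylidenehept-5-yn-1-ol
Product: 6 (5E)-6-methyl-2-methylidenenona-5,8-dien-1-ol, via alkenylzirconocene 5 (not isolated)
Conditions: Cp2Zr(H)Cl (2.3 equiv), THF, rt to 45 °C; then CuCl (10 mol%), LiCl, allyl bromide, 0 °C to rt; H2O
Reagents that add atoms: allyl bromide (3-bromoprop-1-ene), C=CCBr
Why: Hydrozirconation followed by copper-catalysed allylation: the first equivalent of Cp2Zr(H)Cl caps the hydroxyl as a zirconium alkoxide, the second adds H–Zr syn across the alkyne (faster than across the 1,1-disubstituted alkene) and, with a slight excess of hydride and gentle warming, should settle zirconium on the less hindered methyl-bearing carbon, so that transmetalation to copper and allylation with retention place the allyl group trans to the chain and give the E C12=C13 alkene.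

Step 3
Reactants: 7 (S)-linalool [(3S)-3,7-dimethylocta-1,6-dien-3-ol]
Product: 8 triethyl{[(3S)-3,7-dimethylocta-1,6-dien-3-yl]oxy}silane
Conditions: TESOTf, 2,6-lutidine, CH2Cl2, −78 to 0 °C
Reagents that add atoms: triethylsilyl trifluoromethanesulfonate, CC[Si](CC)(CC)OS(=O)(=O)C(F)(F)F
Why: Silylation of the tertiary alcohol with a silyl triflate and a hindered pyridine base is fast at low temperature, leaves the C8 stereocentre untouched, and gives the ether that later keeps the C8 oxygen from opening the C4–C5 epoxide.

Step 4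
Reactants: 8 triethyl{[(3S)-3,7-dimethylocta-1,6-dien-3-yl]oxy}silane
Product: 9 (2E,6S)-2,6-dimethyl-6-[(triethylsilyl)oxy]octa-2,7-dien-1-ol
Conditions: SeO2 (0.3 equiv), t-BuOOH (2.5 equiv), CH2Cl2, 0 °C to rt, stopped short of full conversion
Reagents that add atoms: tert-butyl hydroperoxide, CC(C)(C)OO (source of the new oxygen, delivered through catalytic SeO2, O=[Se]=O)
Why: Selenium dioxide allylic oxidation with tert-butyl hydroperoxide as reoxidant (ene reaction, then [2,3]-sigmatropic shift) attacks the more substituted alkene at its E-methyl group and gives the E allylic alcohol, while the vinyl group has no allylic hydrogen and is left alone.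

Step 5
Reactants: 9 (2E,6S)-2,6-dimethyl-6-[(triethylsilyl)oxy]octa-2,7-dien-1-ol
Product: 10 {[(3S,6E)-8-bromo-3,7-dimethylocta-1,6-dien-3-yl]oxy}triethylsilane
Conditions: CBr4, PPh3, 2,6-lutidine, CH2Cl2, −20 to 0 °C
Reagents that add atoms: carbon tetrabromide, BrC(Br)(Br)Br
Why: Appel bromination converts the primary allylic alcohol into the bromide by SN2 displacement of the oxyphosphonium ion without allylic transposition or change of alkene geometry, and the cold, buffered medium spares the silyl ether.

Step 6
Reactants: 10 {[(3S,6E)-8-bromo-3,7-dimethylocta-1,6-dien-3-yl]oxy}triethylsilane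
Product: 11 tert-butyl (4E,8S)-4,8-dimethyl-8-[(triethylsilyl)oxy]deca-4,9-dienoate
Conditions: tert-butyl acetate, LiN(iPr)2, THF, −78 °C; then 10, DMPU, −78 to −20 °C
Reagents that add atoms: tert-butyl acetate, CC(=O)OC(C)(C)C
Why: Ester enolate alkylation, in which the lithium enolate of tert-butyl acetate displaces the primary allylic bromide by SN2, adds C2 and C1 with the E alkene intact, and the tert-butyl ester resists self-condensation and the basic epoxidation medium that follows.

Step 7
Reactants: 11 tert-butyl (4E,8S)-4,8-dimethyl-8-[(triethylsilyl)oxy]deca-4,9-dienoate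
Product: 12 tert-butyl 3-[(2R,3R)-2-methyl-3-{(3S)-3-methyl-3-[(triethylsilyl)oxy]pent-4-en-1-yl}oxiran-2-yl]propanoate
Conditions: D-fructose-derived Shi ketone (1,2:4,5-di-O-isopropylidene-β-D-erythro-2,3-hexodiulo-2,6-pyranose, 30 mol%), Oxone (2KHSO5·KHSO4·K2SO4), K2CO3, Bu4NHSO4, Na2B4O7/Na2EDTA buffer, MeCN–dimethoxymethane–H2O, 0 °C
Reagents that add atoms: potassium peroxymonosulfate KHSO5 (from Oxone), [K+].[O-]S(=O)(=O)OO
Why: Shi asymmetric epoxidation, in which the chiral dioxirane formed from the D-fructose-derived ketone transfers oxygen through a spiro transition state to one face of the electron-rich E-trisubstituted alkene (the monosubstituted vinyl group is far less reactive), so that catalyst control sets C4 and C5 of the epoxide both as R.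

Step 8
Reactants: 12 tert-butyl 3-[(2R,3R)-2-methyl-3-{(3S)-3-methyl-3-[(triethylsilyl)oxy]pent-4-en-1-yl}oxiran-2-yl]propanoate
Product: 14 (5S)-5-[(1R,4S)-1,4-dihydroxy-4-methylhex-5-en-1-yl]-5-methyloxolan-2-one, via silylated hydroxy lactone 13 (not isolated)
Conditions: (+)-10-camphorsulfonic acid (10 mol%), CH2Cl2, 0 °C; then Bu4NF (THF), 0 °C to rt
Reagents that add atoms: none
Why: Acid-catalysed epoxide opening with neighbouring-group participation, in which the ester carbonyl attacks the protonated epoxide at the tertiary carbon C4 in a 5-exo mode with inversion (C4 becomes S, C5 keeps its R configuration and emerges as the free alcohol) and the alkoxylactonium ion sheds 2-methylpropene to give lactone 13, after which fluoride removes the tertiary silyl ether now that no epoxide is left for the C8 oxygen to attack.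

Step 9
Reactants: 14 (5S)-5-[(1R,4S)-1,4-dihydroxy-4-methylhex-5-en-1-yl]-5-methyloxolan-2-one
Product: 15 (5S)-5-{(1R,4S)-4-hydroxy-4-methyl-1-[(triethylsilyl)oxy]hex-5-en-1-yl}-5-methyloxolan-2-one
Conditions: TESCl, imidazole, DMF, 0 °C to rt
Reagents that add atoms: chlorotriethylsilane, CC[Si](Cl)(CC)CC
Why: Chemoselective silylation, since the secondary C5 alcohol reacts with the silyl chloride–imidazole pair far faster than the tertiary allylic C8 alcohol, which must stay free for the metathesis.

Step 10
Reactants: 15 (5S)-5-{(1R,4S)-4-hydroxy-4-methyl-1-[(triethylsilyl)oxy]hex-5-en-1-yl}-5-methyloxolan-2-one; 6 (5E)-6-methyl-2-methylidenenona-5,8-dien-1-ol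
Product: 16 (5S)-5-{(1R,4S,5E,8E)-4-hydroxy-12-(hydroxymethyl)-4,8-dimethyl-1-[(triethylsilyl)oxy]trideca-5,8,12-trien-1-yl}-5-methyloxolan-2-one
Conditions: second-generation Hoveyda–Grubbs catalyst RuCl2(H2IMes)(=CH-C6H4-2-OiPr) (10 mol%), 6 (3 equiv), 1,4-benzoquinone (20 mol%), CH2Cl2, 40 °C, argon sweep
Reagents that add atoms: none
Why: Olefin cross-metathesis between a vinyl carbinol that does not homodimerise and the unhindered terminal alkene of 6 forms C9=C10 with loss of ethene; the quaternary carbinol beside the new alkene enforces the E geometry, the trisubstituted and 1,1-disubstituted alkenes of 6 are too hindered to compete, and benzoquinone suppresses hydride-mediated migration of the skipped diene.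

Step 11
Reactants: 16 (5S)-5-{(1R,4S,5E,8E)-4-hydroxy-12-(hydroxymethyl)-4,8-dimethyl-1-[(triethylsilyl)oxy]trideca-5,8,12-trien-1-yl}-5-methyloxolan-2-one; 17 acrolein dimethyl acetal (3,3-dimethoxyprop-1-ene)
Product: 18 (5S)-5-{(1R,4S,5E,8E)-4-hydroxy-12-[(1-methoxyprop-2-enoxy)methyl]-4,8-dimethyl-1-[(triethylsilyl)oxy]trideca-5,8,12-trien-1-yl}-5-methyloxolan-2-one
Conditions: 17 (10 equiv), pyridinium p-toluenesulfonate (5 mol%), 5 Å molecular sieves, CH2Cl2, rt; Et3N quench
Reagents that add atoms: none
Why: Acid-catalysed transacetalisation, in which the methoxy-stabilised oxocarbenium ion formed from the excess acetal is captured by the only unhindered hydroxyl (the primary allylic alcohol) while the tertiary C8 alcohol is too hindered and the C5 oxygen is silylated, with the sieves removing methanol to drive the exchange.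

Step 12
Reactants: 18 (5S)-5-{(1R,4S,5E,8E)-4-hydroxy-12-[(1-methoxyprop-2-enoxy)methyl]-4,8-dimethyl-1-[(triethylsilyl)oxy]trideca-5,8,12-trien-1-yl}-5-methyloxolan-2-one
Product: 19 (5S)-5-[(1R,4S,5E,8E)-1,4-dihydroxy-12-[(1-methoxyprop-2-enoxy)methyl]-4,8-dimethyltrideca-5,8,12-trien-1-yl]-5-methyloxolan-2-one
Conditions: Bu4NF, AcOH (1:1), THF, 0 °C to rt
Reagents that add atoms: none
Why: Fluoride-mediated desilylation under acetic acid buffering cleaves the Si–O bond at C5 without touching the base-stable mixed acetal, the lactone or the tertiary allylic alcohol.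

Step 13
Reactants: 19 (5S)-5-[(1R,4S,5E,8E)-1,4-dihydroxy-12-[(1-methoxyprop-2-enoxy)methyl]-4,8-dimethyltrideca-5,8,12-trien-1-yl]-5-methyloxolan-2-one
Product: 21 (5S)-5-[(1R,4S,5E,8E)-11-(furan-3-yl)-1,4-dihydroxy-4,8-dimethylundeca-5,8-dien-1-yl]-5-methyloxolan-2-one, via 2-methoxy-2,5-dihydrofuran 20 (not isolated)
Conditions: second-generation Grubbs catalyst RuCl2(PCy3)(H2IMes)(=CHPh) (5 mol%), 1,4-benzoquinone (10 mol%), CH2Cl2 (0.005 M), 40 °C; then pyridinium p-toluenesulfonate (20 mol%), rt
Reagents that add atoms: none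
Why: The ruthenium benzylidene first exchanges onto the monosubstituted acetal vinyl group of 19, the resulting alkylidene adds across the 1,1-disubstituted C=CH2 five atoms away (cycloaddition to a ruthenacyclobutane, then cycloreversion) to release ethene and the 2-methoxy-2,5-dihydrofuran 20, and pyridinium p-toluenesulfonate then ionises the acetal to a cyclic oxocarbenium ion that loses a proton from the ring CH2 to give the aromatic furan. The closest known reaction type is ring-closing metathesis of mixed allyl acetals of 2-substituted allylic alcohols followed by acid-promoted loss of alcohol, an established entry to 3-substituted furans. The one ring formed is closed as a five-membered ring by ring-closing olefin metathesis, the new bond being C3–C4 of the furan. No stereocentre is created: the acetal carbon of 20 is an epimeric mixture that vanishes on aromatisation, and C4, C5 and C8 are not touched. The step needs chemoselectivity for the two terminal alkenes over C9=C10 and C12=C13, which is secured by their substitution (E-disubstituted next to a fully substituted carbinol, and trisubstituted) and by the seven-membered or larger rings their engagement would require. It also needs an acid weak enough to spare the tertiary allylic C8 alcohol, which the buffered pyridinium salt should provide.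

Compound list
1 | 2-methylprop-2-en-1-ol | C=C(C)CO | starting material
2 | 1-bromobut-2-yne | CC#CCBr | starting material
3 | O,C-dilithiated 2-methylprop-2-en-1-ol (not isolated) | [Li]CC(=C)CO[Li] | intermediate
4 | 2-methylidenehept-5-yn-1-ol | CC#CCCC(=C)CO | intermediate
5 | alkenylzirconocene: (5E)-2-methylidenehept-5-en-1-ol carrying a ZrCp2Cl unit on oxygen and on C6 (not isolated) | C/C(=C\CCC(=C)CO[Zr](Cl)(C1C=CC=C1)C1C=CC=C1)[Zr](Cl)(C1C=CC=C1)C1C=CC=C1 | intermediate
6 | (5E)-6-methyl-2-methylidenenona-5,8-dien-1-ol | C/C(=C\CCC(=C)CO)CC=C | intermediate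
7 | (S)-linalool, (3S)-3,7-dimethylocta-1,6-dien-3-ol | C=C[C@@](C)(O)CCC=C(C)C | starting material
8 | triethyl{[(3S)-3,7-dimethylocta-1,6-dien-3-yl]oxy}silane | C=C[C@@](C)(O[Si](CC)(CC)CC)CCC=C(C)C | intermediate
9 | (2E,6S)-2,6-dimethyl-6-[(triethylsilyl)oxy]octa-2,7-dien-1-ol | C=C[C@@](C)(O[Si](CC)(CC)CC)CC/C=C(\C)CO | intermediate
10 | {[(3S,6E)-8-bromo-3,7-dimethylocta-1,6-dien-3-yl]oxy}triethylsilane | C=C[C@@](C)(O[Si](CC)(CC)CC)CC/C=C(\C)CBr | intermediate
11 | tert-butyl (4E,8S)-4,8-dimethyl-8-[(triethylsilyl)oxy]deca-4,9-dienoate | C=C[C@@](C)(O[Si](CC)(CC)CC)CC/C=C(\C)CCC(=O)OC(C)(C)C | intermediate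
12 | tert-butyl 3-[(2R,3R)-2-methyl-3-{(3S)-3-methyl-3-[(triethylsilyl)oxy]pent-4-en-1-yl}oxiran-2-yl]propanoate | C=C[C@@](C)(O[Si](CC)(CC)CC)CC[C@H]1O[C@]1(C)CCC(=O)OC(C)(C)C | intermediate
13 | (5S)-5-{(1R,4S)-1-hydroxy-4-methyl-4-[(triethylsilyl)oxy]hex-5-en-1-yl}-5-methyloxolan-2-one (not isolated) | C=C[C@@](C)(O[Si](CC)(CC)CC)CC[C@@H](O)[C@]1(C)CCC(=O)O1 | intermediate
14 | (5S)-5-[(1R,4S)-1,4-dihydroxy-4-methylhex-5-en-1-yl]-5-methyloxolan-2-one | C=C[C@@](C)(O)CC[C@@H](O)[C@]1(C)CCC(=O)O1 | intermediate
15 | (5S)-5-{(1R,4S)-4-hydroxy-4-methyl-1-[(triethylsilyl)oxy]hex-5-en-1-yl}-5-methyloxolan-2-one | C=C[C@@](C)(O)CC[C@@H](O[Si](CC)(CC)CC)[C@]1(C)CCC(=O)O1 | intermediate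
16 | (5S)-5-{(1R,4S,5E,8E)-4-hydroxy-12-(hydroxymethyl)-4,8-dimethyl-1-[(triethylsilyl)oxy]trideca-5,8,12-trien-1-yl}-5-methyloxolan-2-one | C/C(=C\CCC(=C)CO)C/C=C/[C@@](C)(O)CC[C@@H](O[Si](CC)(CC)CC)[C@]1(C)CCC(=O)O1 | intermediate
17 | acrolein dimethyl acetal (3,3-dimethoxyprop-1-ene) | C=CC(OC)OC | starting material
18 | (5S)-5-{(1R,4S,5E,8E)-4-hydroxy-12-[(1-methoxyprop-2-enoxy)methyl]-4,8-dimethyl-1-[(triethylsilyl)oxy]trideca-5,8,12-trien-1-yl}-5-methyloxolan-2-one (either acetal epimer) | C/C(=C\CCC(=C)COC(OC)C=C)C/C=C/[C@@](C)(O)CC[C@@H](O[Si](CC)(CC)CC)[C@]1(C)CCC(=O)O1 | intermediate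
19 | (5S)-5-[(1R,4S,5E,8E)-1,4-dihydroxy-12-[(1-methoxyprop-2-enoxy)methyl]-4,8-dimethyltrideca-5,8,12-trien-1-yl]-5-methyloxolan-2-one (either acetal epimer) | C/C(=C\CCC(=C)COC(OC)C=C)C/C=C/[C@@](C)(O)CC[C@@H](O)[C@]1(C)CCC(=O)O1 | intermediate
20 | (5S)-5-[(1R,4S,5E,8E)-1,4-dihydroxy-11-(5-methoxy-2,5-dihydrofuran-3-yl)-4,8-dimethylundeca-5,8-dien-1-yl]-5-methyloxolan-2-one (either acetal epimer, not isolated) | C/C(=C\CCC2=CC(OC)OC2)C/C=C/[C@@](C)(O)CC[C@@H](O)[C@]1(C)CCC(=O)O1 | intermediate
21 | (5S)-5-[(1R,4S,5E,8E)-11-(furan-3-yl)-1,4-dihydroxy-4,8-dimethylundeca-5,8-dien-1-yl]-5-methyloxolan-2-one (CNP0151262.1) | C/C(=C\CCc1ccoc1)C/C=C/[C@@](C)(O)CC[C@@H](O)[C@]1(C)CCC(=O)O1 | target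

Total step count: 13. Longest linear sequence: 11 steps (steps 3–13, from (S)-linalool); steps 1–2 supply the second cross-metathesis partner.

Steps most likely to fail

1. Step 10 (cross-metathesis). The hindered vinyl carbinol may turn over slowly, so that the excess triene is consumed by self-metathesis and its skipped diene drifts into conjugation by hydride-mediated double-bond migration. The fallback sets out from 15 and comes back at 16. Cross-metathesis of 15 with an excess of cheap (Z)-but-2-ene-1,4-diyl diacetate (second-generation Hoveyda–Grubbs catalyst RuCl2(H2IMes)(=CH-C6H4-2-OiPr), CH2Cl2, 40 °C) should give the E allylic acetate (2E,4S,7R)-4-hydroxy-4-methyl-7-[(2S)-2-methyl-5-oxooxolan-2-yl]-7-[(triethylsilyl)oxy]hept-2-en-1-yl acetate F1. A Pd(PPh3)4-catalysed allyl–alkenyl coupling of F1 with alkenylzirconocene 5 (about two equivalents, generated from 4 as in step 2) would then form the C11–C12 bond at the unhindered allyl terminus with retention of both alkene geometries, and aqueous work-up frees the primary alcohol to give 16.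

2. Step 2 (hydrozirconation–allylation). Regiochemical equilibration of the alkenylzirconium may be incomplete, leaving material allylated at C13, and the excess hydride demanded by the free hydroxyl may also add to the 1,1-disubstituted alkene. The fallback sets out from 1 (through dianion 3) and comes back at 6; it takes the alkene geometry from an E-selective allylic oxidation instead. Alkylation of 3 with prenyl bromide gives 6-methyl-2-methylidenehept-5-en-1-ol F2, and TBSCl/imidazole gives tert-butyldimethyl[(6-methyl-2-methylidenehept-5-en-1-yl)oxy]silane F3. SeO2/t-BuOOH oxidises the E-methyl group of the trisubstituted alkene to (2E)-6-({[tert-butyl(dimethyl)silyl]oxy}methyl)-2-methylhepta-2,6-dien-1-ol F4, and Appel bromination gives {[(5E)-7-bromo-6-methyl-2-methylidenehept-5-en-1-yl]oxy}(tert-butyl)dimethylsilane F5. Stille coupling with tributyl(vinyl)stannane (Pd2(dba)3, AsPh3, THF) gives tert-butyldimethyl{[(5E)-6-methyl-2-methylidenenona-5,8-dien-1-yl]oxy}silane F6, and Bu4NF returns 6.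

3. Step 13 (ring closure and aromatisation). The skipped diene may migrate under ruthenium hydride catalysis during the ring closure, and the acid stage may stall at the methoxy-dihydrofuran or ionise the tertiary allylic alcohol. The fallback sets out from 14 and comes back at 21, carrying the furan preformed through a single cross-metathesis. Commercial 2-(furan-3-yl)ethan-1-ol is converted (I2, PPh3, imidazole) into 3-(2-iodoethyl)furan F7, which alkylates prop-1-ynyllithium (THF/DMPU) to give 3-(pent-3-yn-1-yl)furan F8. Hydrozirconation (Cp2Zr(H)Cl, THF; here with no hydroxyl or second alkene to complicate it) gives chloro[(2E)-5-(furan-3-yl)pent-2-en-2-yl]bis(cyclopentadienyl)zirconium F9, and CuCl-catalysed allylation gives 3-[(3E)-4-methylhepta-3,6-dien-1-yl]furan F10. Cross-metathesis of F10 (in excess) with diol lactone 14 under the conditions of step 10 should give 21 directly, a 3-alkylfuran being compatible with the ruthenium carbene.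

Further compounds
F1 | step 10 | (2E,4S,7R)-4-hydroxy-4-methyl-7-[(2S)-2-methyl-5-oxooxolan-2-yl]-7-[(triethylsilyl)oxy]hept-2-en-1-yl acetate | CC(=O)OC/C=C/[C@@](C)(O)CC[C@@H](O[Si](CC)(CC)CC)[C@]1(C)CCC(=O)O1
F2 | step 2 | 6-methyl-2-methylidenehept-5-en-1-ol | CC(C)=CCCC(=C)CO
F3 | step 2 | tert-butyldimethyl[(6-methyl-2-methylidenehept-5-en-1-yl)oxy]silane | CC(C)=CCCC(=C)CO[Si](C)(C)C(C)(C)C
F4 | step 2 | (2E)-6-({[tert-butyl(dimethyl)silyl]oxy}methyl)-2-methylhepta-2,6-dien-1-ol | OC/C(C)=C/CCC(=C)CO[Si](C)(C)C(C)(C)C
F5 | step 2 | {[(5E)-7-bromo-6-methyl-2-methylidenehept-5-en-1-yl]oxy}(tert-butyl)dimethylsilane | BrC/C(C)=C/CCC(=C)CO[Si](C)(C)C(C)(C)C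
F6 | step 2 | tert-butyldimethyl{[(5E)-6-methyl-2-methylidenenona-5,8-dien-1-yl]oxy}silane | C/C(=C\CCC(=C)CO[Si](C)(C)C(C)(C)C)CC=C
F7 | step 13 | 3-(2-iodoethyl)furan | ICCc1ccoc1
F8 | step 13 | 3-(pent-3-yn-1-yl)furan | CC#CCCc1ccoc1
F9 | step 13 | chloro[(2E)-5-(furan-3-yl)pent-2-en-2-yl]bis(cyclopentadienyl)zirconium | C/C(=C\CCc1ccoc1)[Zr](Cl)(C1C=CC=C1)C1C=CC=C1
F10 | step 13 | 3-[(3E)-4-methylhepta-3,6-dien-1-yl]furan | C/C(=C\CCc1ccoc1)CC=C
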